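| setting | Sunday's | Thursday's | Saturday's |
|---|---|---|---|
| starting material | 0.500 M | 0.500 M | 0.200 M |
| partner | 0.550 M | 1.10 M | 0.220 M |
| time |  |  | 13 min |

| run | time / min | [target] / M |
|---|---|---|
| Sunday's run | 0.52 | 0.028 |
| Sunday's run | 0.89 | 0.055 |
| Sunday's run | 1.5 | 0.073 |
| Sunday's run | 2.6 | 0.114 |
| Sunday's run | 4.4 | 0.179 |
| Sunday's run | 7.6 | 0.242 |
| Sunday's run | 13 | 0.313 |
| Thursday's run | 0.52 | 0.046 |
| Thursday's run | 0.89 | 0.076 |
| Thursday's run | 1.5 | 0.115 |
| Thursday's run | 2.6 | 0.175 |
| Thursday's run | 4.4 | 0.258 |
| Thursday's run | 7.6 | 0.345 |
| Thursday's run | 13 | 0.417 |

(readings scatter by 0.005 M)

* how the opening rate goes with [partner] round the charge of the Sunday's run: the exponent of the rate at two percent of starting material gone to target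
* target in the Saturday's run at 13 min, as a share of the starting material charged
* which of these the readings show (the product decays / the second partner is lost by itself / the by-product binds the second partner / the two partners rest in a complex)

- Overall: starting material + partner -> target.
- Constant volume, constant temperature.
- Readings of a species count what is bound in complexes too.
- "The second partner" is partner.
- An order is taken over about fifteen percent of the charge, up and down.

- At 7.6 min, Thursday's flask, charged with twice the partner of Sunday's flask, has turned 69.0% of its starting material against 48.4% in Sunday's. I work each reading through the integrated second-order law, which allows for what each flask has used, and Sunday's constant over Thursday's reads 1.24.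
- First extreme: with no binding, the flask is plain second-order and that ratio is 1. Saturday's charges are 0.400 of Sunday's, so its clock runs slower by that factor, and 13 min in Saturday's flask equals 5.20 min in Sunday's, where the readings interpolate to 39.7%.
- Second extreme: with binding strong enough to hold the two partners in a complex (the resting state), the rate goes as the product of the charges over their sum. Thursday's sum is 1.52 times Sunday's, so that is the ratio here, and dilution leaves the clock alone, so Saturday's share equals Sunday's 62.6% at 13 min.
- The reading lies between these ratios, so I place Saturday's share between 39.7% and 62.6%.
- My rule is the binding load: the number, proportional to the sum of the two charges, such that the rate is the second-order rate divided by one plus the load. A load of one is the crossing between the extremes.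
- The ratio reading then gives Sunday's load as 0.816, below the crossing.
- Saturday's load is 0.327, below the crossing, which stretches the equivalent Sunday time to 7.12 min. Sunday's readings interpolate there to 46.9%, and that is my figure.
- The partner's part of the load gives me an order of 0.765.
- The forecast says 0.77, 44% and the two partners rest in a complex: "Reversible resting in a complex fits". Its share is lower than mine, and its order stands level with mine.
- Saturday's flask gives 45.5%, the order round Sunday's charge is 0.80, and the readings show that the two partners rest in a complex, so the forecast held.

    starting material + partner ⇌ target + by-product (0.3648 /M/min, 0.03960 /M/min)
    starting material + partner ⇌ idle substrate-reagent adduct, settled at all times (0.8940 /M)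

- The back step has 0.0396 /M/min against 0.365 /M/min forward. Thursday's load is 1.24, past the crossing, and the rule carries Sunday's 2.83 min to 1.75 min for a quarter of the charge as target, which Thursday's flask reaches at 1.64 min.

The data are calculated with constants of no real substance; the scatter is artificial.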